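Scale the charge and watch the yield.

in all of them: Q 6.00 × 10⁻⁴ M

| charge | X | L | time |
|---|---|---|---|
| birch | 0.300 M | 0.300 M |  |
| alder | 0.120 M | 0.120 M |  |
| oak | 0.300 M | 0.150 M |  |
| elm | 0.900 M | 0.300 M |  |
| larch | 1.20 M | 1.20 M | 16 min |

- birch run (time / min: [Z] / M): 0.64: 0.0154; 1.4: 0.0254; 3.2: 0.0515; 7.2: 0.0834; 16: 0.1286
- alder run (time / min: [Z] / M): 0.64: 0.0043; 1.4: 0.0111; 3.2: 0.0153; 7.2: 0.0297; 16: 0.0505
- oak run (time / min: [Z] / M): 0.64: 0.0091; 1.4: 0.0135; 3.2: 0.0346; 7.2: 0.0567; 16: 0.0892
- elm run (time / min: [Z] / M): 0.64: 0.0233; 1.4: 0.0423; 3.2: 0.0810; 7.2: 0.1328; 16: 0.2075

(standard deviation of a reading: 0.002 M)

- Overall: X + L -> Z, with Q as catalyst.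
- Constant volume, constant temperature.
- Bound and free are read together.
- "The second partner" is L.
- An order is taken over about fifteen percent of the charge, up and down.

- apparent order in [X] of the starting rate, round the charge of the birch run (the rate where two percent of its X have turned into Z) (one fixed amount of Z, the same in the runs compared)
- apparent order in [L] of the starting rate, round the charge of the birch run (the rate where two percent of its X have turned into Z)
- the alder run starts with 0.180 M less of X and of L than the birch run, and with no Z. Compared where both hold the same amount of X, once fifteen percent of what the alder run was charged with has turned into Z, is the alder run faster, slower or alike (within a tenth)?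
- Z in the larch run at 16 min, as a share of the X charged

The larch run charges 4.00 times what the birch run charges, of X and of L alike, so the question is how Z at 16 min follows the charge. You can solve two extreme versions in your head. Suppose first that the rate takes no notice of the amounts of X and L, zero order in both partners: the larch run then makes the same 0.1286 M as the birch run, and that is 10.7% of its X. Suppose instead that the rate is plainly proportional to X times L: for equal charges, share over one minus share grows with the charge, so the birch share of 42.9% becomes 75.0% in the larch run.

Now ask what power of the charge Z at a fixed time follows. The first version gives a power of zero, the second 1.40. The readings at 16 min place the flask between them. Raising X from the birch run to the elm run gives a power of 0.435, and lowering L from the birch run to the oak run gives 0.528. Added, they make 0.963, the charge exponent: the power of the charge that Z at a fixed time follows when X and L rise together. An exponent near one means the share turned at a given time changes little with the charge.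

My own reckoning for the larch run is therefore 0.489 M, or 40.7% of its X. Between the alder and birch runs the same exponent reads 1.02, higher. That is a hint, no more, that it falls as the charge rises, so I hold my figure as being on the high side.

The forecast gives orders of 0.63 in X and 0.68 in L, calls the alder run faster, and puts the larch run at 47%, holding that “both partners partly saturate the catalyst”. Its larch share stands above mine by 6.3 percentage points.

The larch run gives 37.0% of its X as Z at 16 min, less than the forecast's 47% and less than my 40.7%. The orders come out at 0.53 and 0.67, and the alder run is faster, by a rate ratio of 3.8.

    Q + X ⇌ QX, settled at all times (3.710 /M)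
    QX + L → Z + Q + J (538.2 /M/min)
    Q + Z ⇌ QZ, settled at all times (29.20 /M)
    2 L ⇌ L2, settled at all times (4.100 /M)

Counted from the birch run, that share means an exponent of 0.894, lower than my 0.963. Shares stand close at the lower charges too: Z in the alder run, charged 2.50 times less than the birch run, comes to a quarter of its charge at 6.66 min, against 5.94 min for Z in the birch run.

All runs were computed with made-up constants, and the scatter is random.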